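A direct plan would take both rings from methyl olivetolate A1. Exhaustive O-methylation and saponification would give 2,4-dimethoxy-6-pentylbenzoic acid A2. Acylation of the 4-OH of a second A1 by activated A2 would give the 2-hydroxy depside methyl ester A3. The ester methyl of A3 would then have to be moved to the 2-OH so that the carboxyl is free.
Its weakest steps would be:
- The closing methyl relocation with hot iodide: it has no close precedent, and a phenoxide plus iodide at high temperature beside a depside ester and three aryl methyl ethers invites transacylation and ether cleavage. Plain saponification instead would cut the depside first.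
- The depside esterification: a di-ortho-substituted benzoic acid must be forced through an acylium-type anhydride onto one of the two phenols of A1, and site control rests only on a hydrogen bond.
- The methylation/saponification to A2: resorcinol anions also C-methylate, the hindered ester needs hot hydroxide, and the ester methyl is put on only to be taken off.

**Retrosynthetic overview**
Ring A is the 2,4-dimethoxy-6-pentylbenzoyl ring (C1'–C6') and ring B the benzoic acid ring (C1–C6). The key disconnection cuts both bonds of the depside carbonyl carbon, C1'–C(=O) and C(=O)–O(C4), which leaves a ring A aryl iodide, CO and a ring B phenol; these are joined by one Pd-catalysed carbonylative coupling.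
Ring B: 2-methoxy-6-methylbenzoic acid 1 already holds 2-OMe and the carboxyl; as tert-butyl ester 2 it is butylated at the methyl group with 1-iodobutane 3 to give 4. The single oxygen at C4 is then installed by sterically controlled C–H borylation (boronate 5) and oxidation to phenol 6, since C4–H is the only ring C–H with hydrogen on both sides.
Ring A: olivetol dimethyl ether 7 is iodinated once to 8; then 6, 8 and CO give tert-butyl planaate 9, and acid frees planaic acid 10.
Both benzene rings are bought, so no ring is closed; ring B is completed first, ring A second, and they are joined last. The weak steps are avoided because ring B never carries two hydroxyls or a methyl ester, the di-ortho-substituted acid is never made or activated, and the carboxyl is freed by alkyl–oxygen acidolysis that cannot touch the depside ester.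

Key step: step 5

Remark: the target has no stereocentre; compounds 1, 3 and 7 are taken as commercial.

Step 1
Reactants: 1 2-methoxy-6-methylbenzoic acid
Product: 2 tert-butyl 2-methoxy-6-methylbenzoate
Conditions: t-BuOC(=NH)CCl3 (2 equiv), CH2Cl2/cyclohexane (1:2), rt, 18 h
Reagents that add atoms: tert-butyl 2,2,2-trichloroacetimidate, CC(C)(C)OC(=N)C(Cl)(Cl)Cl
Why: The acid protonates the imidate and its carboxylate oxygen traps the tert-butyl cation (O-alkylation with alkyl–oxygen bond formation), so the carbonyl between 2-OMe and 6-methyl never has to be attacked.

Step 2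
Reactants: 2 tert-butyl 2-methoxy-6-methylbenzoate; 3 1-iodobutane
Product: 4 tert-butyl 2-methoxy-6-pentylbenzoate
Conditions: LiN(i-Pr)2 (1.15 equiv), THF, −78 °C, 30 min; then 3 (1.3 equiv), −78 to 0 °C; aq NH4Cl
Reagents that add atoms: none
Why: Lateral lithiation of an ortho-toluate ester gives the ester-stabilised benzylic anion, which is C-alkylated by the primary iodide in an SN2 reaction, while the tert-butyl ester resists self-condensation; no stereocentre is formed.

Step 3
Reactants: 4 tert-butyl 2-methoxy-6-pentylbenzoate
Product: 6 tert-butyl 4-hydroxy-2-methoxy-6-pentylbenzoate, via tert-butyl 4-(pinacolboryl)-2-methoxy-6-pentylbenzoate 5 (not isolated)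
Conditions: [Ir(OMe)(cod)]2 (1.5 mol %), 4,4'-di-tert-butyl-2,2'-bipyridine (3 mol %), B2pin2 (1.0 equiv), THF, 80 °C, 16 h; evaporate; then Oxone (2KHSO5·KHSO4·K2SO4; 1.1 equiv KHSO5), acetone/H2O (1:1), rt, 15 min; aq NaHSO3
Reagents that add atoms: bis(pinacolato)diboron, CC1(C)OB(OC1(C)C)B1OC(C)(C)C(C)(C)O1 (its boryl group sits only in 5); potassium peroxymonosulfate (active salt of Oxone), [K+].[O-]S(=O)(=O)OO (its terminal oxygen becomes the phenol oxygen of 6)
Why: Iridium-catalysed aromatic C–H borylation is ruled by sterics and in this 1,2,3-trisubstituted ring should take C4–H, the only C–H flanked by two hydrogens (C3–H lies next to OMe, C5–H next to pentyl); peroxymonosulfate then oxidises the aryl boronate in the same pot by aryl shift from boron to oxygen (one-pot C–H borylation/oxidation to a phenol).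

Step 4
Reactants: 7 1,3-dimethoxy-5-pentylbenzene (olivetol dimethyl ether)
Product: 8 2-iodo-1,5-dimethoxy-3-pentylbenzene (= 1-iodo-2,4-dimethoxy-6-pentylbenzene)
Conditions: N-iodosuccinimide (1.05 equiv), MeCN, 0 °C to rt, dark; aq Na2S2O3
Reagents that add atoms: N-iodosuccinimide, O=C1CCC(=O)N1I
Why: Electrophilic aromatic iodination of a 5-alkylresorcinol dimethyl ether goes para to one methoxy group and ortho to the other (C4 and C6 of 7 are equivalent), as its halogenations and formylations do, and not to the crowded C2 between the two methoxy groups; one equivalent of reagent limits di-iodination.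

Step 5
Reactants: 8 2-iodo-1,5-dimethoxy-3-pentylbenzene (1.2 equiv); 6 tert-butyl 4-hydroxy-2-methoxy-6-pentylbenzoate
Product: 9 tert-butyl planaate (tert-butyl 4-[(2,4-dimethoxy-6-pentylbenzoyl)oxy]-2-methoxy-6-pentylbenzoate)
Conditions: Pd(OAc)2 (5 mol %), Xantphos (7.5 mol %), Et3N (3 equiv), CO (balloon, 1 atm), toluene, 100 °C, 16 h
Reagents that add atoms: carbon monoxide, [C-]#[O+]
Why: Zerovalent palladium, formed in situ from Pd(OAc)2 and Xantphos, adds to the C–I bond of 8, CO inserts into the aryl–palladium bond to give an aroylpalladium iodide, the phenoxide of 6 (Et3N) takes the place of iodide, and C(acyl)–O bond formation releases 9 and returns zerovalent palladium. The closest known reaction type is the Pd-catalysed aryloxycarbonylation of aryl iodides with phenols (Heck carbonylation) under one atmosphere of CO with wide-bite-angle bisphosphines. No ring is closed and no stereocentre is formed; the step makes both bonds of the depside carbonyl carbon at once, C1'–C(=O) on ring A and C(=O)–O on C4 of ring B, from three components. It needs CO insertion to outrun direct aryl–O coupling and hydrodeiodination, and the two ortho groups of 8 (2'-OMe, 6'-pentyl) help, because they retard aryl–O reductive elimination while migration of the electron-rich aryl group to CO relieves crowding at palladium. Site selectivity is given by the substrates: 6 has one OH only, made acidic enough for Et3N by the para ester, and the tert-butyl ester, the aryl ethers and the new aryl ester are inert to the catalyst. The hindered carbonyl is thus built on the metal and never has to be activated as a free di-ortho-substituted acid.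

Step 6
Reactants: 9 tert-butyl planaate
Product: 10 planaic acid (4-[(2,4-dimethoxy-6-pentylbenzoyl)oxy]-2-methoxy-6-pentylbenzoic acid)
Conditions: CF3CO2H/CH2Cl2 (1:4), 0 °C to rt, 2 h; evaporate with toluene
Reagents that add atoms: none
Why: Acidolysis of the tert-butyl ester by alkyl–oxygen fission (AAL1, loss of isobutene) needs neither nucleophile nor base, so the depside aryl ester and the three aryl methyl ethers should stay intact.

**Compound list**
1 | 2-methoxy-6-methylbenzoic acid | Cc1cccc(OC)c1C(=O)O | starting material
2 | tert-butyl 2-methoxy-6-methylbenzoate | Cc1cccc(OC)c1C(=O)OC(C)(C)C | intermediate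
3 | 1-iodobutane | CCCCI | starting material
4 | tert-butyl 2-methoxy-6-pentylbenzoate | CCCCCc1cccc(OC)c1C(=O)OC(C)(C)C | intermediate
5 | tert-butyl 4-(pinacolboryl)-2-methoxy-6-pentylbenzoate | CCCCCc1cc(B2OC(C)(C)C(C)(C)O2)cc(OC)c1C(=O)OC(C)(C)C | intermediate (not isolated)
6 | tert-butyl 4-hydroxy-2-methoxy-6-pentylbenzoate | CCCCCc1cc(O)cc(OC)c1C(=O)OC(C)(C)C | intermediate
7 | 1,3-dimethoxy-5-pentylbenzene (olivetol dimethyl ether) | CCCCCc1cc(OC)cc(OC)c1 | starting material
8 | 2-iodo-1,5-dimethoxy-3-pentylbenzene | CCCCCc1cc(OC)cc(OC)c1I | intermediate
9 | tert-butyl planaate (tert-butyl 4-[(2,4-dimethoxy-6-pentylbenzoyl)oxy]-2-methoxy-6-pentylbenzoate) | CCCCCc1cc(OC(=O)c2c(CCCCC)cc(OC)cc2OC)cc(OC)c1C(=O)OC(C)(C)C | intermediate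
10 | planaic acid (achiral) | CCCCCc1cc(OC(=O)c2c(CCCCC)cc(OC)cc2OC)cc(OC)c1C(=O)O | target

Total step count: 6. Longest linear sequence: 5 steps (steps 1, 2, 3, 5, 6).

**Steps most likely to fail**

Step 5 (key step). The di-ortho-substituted aryl iodide may turn over slowly under CO, so that 8 is hydrodeiodinated or palladium precipitates before the weakly nucleophilic phenoxide of 6 is acylated. The fallback brings in the carbonyl carbon as CO2 and closes the ester by classical acylation. It sets out from 8: iodine–lithium exchange (n-BuLi, THF, −78 °C) and a CO2 quench would give 2,4-dimethoxy-6-pentylbenzoic acid F1. (COCl)2 with catalytic DMF in CH2Cl2 would give 2,4-dimethoxy-6-pentylbenzoyl chloride F2. F2 would acylate 6 (Et3N, catalytic 4-(dimethylamino)pyridine, CH2Cl2, 0 °C to rt), and the route is rejoined at 9.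

Step 3. Borylation of the electron-rich, 1,2,3-trisubstituted ring may be incomplete, so that 4 is carried into the oxidation, or the new phenol may be over-oxidised by excess peroxymonosulfate. The fallback bypasses the phenol and makes the aryl C4–O bond from the boronate. It sets out from 4: the borylation is run alone and 5 is isolated by chromatography. The pinacol ester is cleaved (NaIO4, NH4OAc, acetone/H2O) to [4-(tert-butoxycarbonyl)-3-methoxy-5-pentylphenyl]boronic acid F3. Copper-mediated O-arylation of acid F1 (made from 8 as above) with F3 (Cu(OTf)2, urea, EtOAc, air, 60 °C; Chan–Lam coupling of a carboxylic acid) would give 9 directly, where the route is rejoined. Steps 3 and 5 are then both replaced.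

Step 2. The benzylic anion may undergo Claisen-type self-condensation with unreacted 2, or proton exchange may lead to double butylation. The fallback runs the alkylation on the free acid, whose carboxylate cannot be attacked. It sets out from 1: LiN(i-Pr)2 (2.2 equiv, THF, −78 to 0 °C) would give the carboxylate/benzyl dianion, which with 3 would give 2-methoxy-6-pentylbenzoic acid F4. tert-Butylation as in step 1 (t-BuOC(=NH)CCl3) would rejoin the route at 4.

**Further compounds**
F1 | step 5 | 2,4-dimethoxy-6-pentylbenzoic acid | CCCCCc1cc(OC)cc(OC)c1C(=O)O
F2 | step 5 | 2,4-dimethoxy-6-pentylbenzoyl chloride | CCCCCc1cc(OC)cc(OC)c1C(=O)Cl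
F3 | step 3 | [4-(tert-butoxycarbonyl)-3-methoxy-5-pentylphenyl]boronic acid | CCCCCc1cc(B(O)O)cc(OC)c1C(=O)OC(C)(C)C
F4 | step 2 | 2-methoxy-6-pentylbenzoic acid | CCCCCc1cccc(OC)c1C(=O)O
A1 | direct plan | methyl olivetolate (methyl 2,4-dihydroxy-6-pentylbenzoate) | CCCCCc1cc(O)cc(O)c1C(=O)OC
A2 | direct plan | 2,4-dimethoxy-6-pentylbenzoic acid | CCCCCc1cc(OC)cc(OC)c1C(=O)O
A3 | direct plan | methyl 4-[(2,4-dimethoxy-6-pentylbenzoyl)oxy]-2-hydroxy-6-pentylbenzoate | CCCCCc1cc(OC(=O)c2c(CCCCC)cc(OC)cc2OC)cc(O)c1C(=O)OC
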